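**Plan**

1. Carbons are numbered as in the germacrane skeleton (ring C1–C10, lactone carbons C11–C13). The last bond cut is O–C1: the dihydrofuran O–C1=C2–C3–C4 that bridges the ten-membered carbocycle is the C4 tertiary alcohol added across a C1≡C2 ring alkyne.
2. Before that, the two acyl groups come off and the ylidene butenolide (C7=C11, O–C12) is cut back to the C6 ketone of a cyclodec-5-ynone and a silyloxypyruvate.
3. The ynone is traced to a decalin epoxy ketone (C1–C6 bond restored). Ring A is opened at C1–C2, ring B at C1=C6, and the chain is cut at C5–C6, C6–C7 and C9–C10 into two dithianes and two chiral epoxides.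
4. Forward: ring B (aldol condensation), ring A (Nozaki–Hiyama–Kishi), fragmentation of the shared bond to the ten-membered ynone, butenolide annulation, deprotection and acylation, dihydrofuran last.
5. Stereochemistry: C4 from (S)-2-methylglycidol, C8 from (R)-epichlorohydrin, C10 by methyl addition anti to the C8 silyloxy group. The C5=C6 geometry is fixed by the ring, and the decalin centres C1, C2, C6 need no control because the fragmentation erases them.
6. The butenolide is built before the ring closure so that no ketone competes for the alkyne and the enol ether never meets enolate chemistry.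

Key step: step 25

Remark: lithiated dithianes are taken to attack epichlorohydrin at the oxirane CH2 with re-closure to the epoxide, the usual course, so the carbinol carbon is not inverted.

**Route**

Step 1
Reactants: 1 (S)-2-methylglycidol
Product: 2 (R)-2-methylpent-4-ene-1,2-diol
Conditions: CH2=CHMgBr (3 equiv), CuI (10 mol %), THF, −30 → 0 °C
Reagents that add atoms: vinylmagnesium bromide, C=C[Mg]Br
Why: Copper-catalysed Grignard opening of the 2,2-disubstituted epoxide should occur by SN2 attack at its CH2 terminus (C3), so the C4 carbinol centre of 1 is carried over untouched.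

Step 2
Reactants: 2 (R)-2-methylpent-4-ene-1,2-diol
Product: 4 (R)-2-methyl-2-(prop-2-enyl)oxirane, via primary tosylate 3 (not isolated)
Conditions: NaH (2.2 equiv), 1-(p-toluenesulfonyl)imidazole (1.05 equiv), THF, 0 °C → rt
Reagents that add atoms: none
Why: Selective sulfonylation of the primary alkoxide and intramolecular Williamson closure by the tertiary alkoxide should give the epoxide in one flask; the C4–O bond is never broken, so configuration is retained.

Step 3
Reactants: 5 2-methyl-1,3-dithiane; 6 (R)-epichlorohydrin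
Product: 8 (R)-2-[(2-methyl-1,3-dithian-2-yl)methyl]oxirane, via lithium chlorohydrin alkoxide 7 (not isolated)
Conditions: n-BuLi, THF, −30 °C; then 6, −78 °C → rt
Reagents that add atoms: none
Why: Corey–Seebach alkylation in which lithiated 5 opens the oxirane of 6 at its CH2 and the alkoxide 7 displaces chloride to re-form an epoxide, so the carbinol carbon (C8) is untouched while the dithiane carbon becomes C10 and its methyl C1.

Step 4
Reactants: 9 2-(tert-butyldimethylsilyl)-1,3-dithiane; 8 (R)-2-[(2-methyl-1,3-dithian-2-yl)methyl]oxirane; 4 (R)-2-methyl-2-(prop-2-enyl)oxirane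
Product: 12 2-[(R)-2-hydroxy-2-methylpent-4-enyl]-2-[(R)-2-(tert-butyldimethylsilyloxy)-3-(2-methyl-1,3-dithian-2-yl)propyl]-1,3-dithiane, via lithium silylcarbinolate 10 (not isolated), via lithiated silyl ether 11 (not isolated)
Conditions: t-BuLi, Et2O, −78 → −45 °C; then 8, −78 → −25 °C; then 4, HMPA–THF, −78 → 0 °C; H2O
Reagents that add atoms: none
Why: Three-component dithiane linchpin coupling in which lithiated 9 opens 8 at CH2 (C7), HMPA triggers the 1,4-Brook rearrangement of 10 that moves silicon to the C8 oxygen and frees the C6 carbanion 11, and 11 opens 4 at CH2 (C5); both epoxides react at the unsubstituted carbon, so C8 and C4 keep their configuration.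

Step 5
Reactants: 12 the tertiary alcohol from step 4
Product: 13 C4 triethylsilyl ether of 12
Conditions: Et3SiOTf, 2,6-lutidine, CH2Cl2, −78 → 0 °C
Reagents that add atoms: triethylsilyl triflate, CC[Si](CC)(CC)OS(=O)(=O)C(F)(F)F
Why: Silyl triflate silylation of the hindered tertiary C4 alcohol should protect it against retro-aldol cleavage and β-elimination in the enolate steps that follow.

Step 6
Reactants: 13 bis-dithiane
Product: 14 (4R,8R)-4-(tert-butyldimethylsilyloxy)-8-methyl-8-(triethylsilyloxy)undec-10-ene-2,6-dione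
Conditions: PhI(O2CCF3)2, NaHCO3, MeCN–H2O (9:1), 0 °C
Reagents that add atoms: water, O
Why: Oxidative dethioacetalisation with the hypervalent iodine reagent under bicarbonate buffer should free both ketones (C6 and C10) while sparing the silyl ethers and the terminal alkene.

Step 7
Reactants: 14 the 2,6-diketone
Product: 15 (5S)-5-(tert-butyldimethylsilyloxy)-3-hydroxy-3-[(R)-2-methyl-2-(triethylsilyloxy)pent-4-enyl]cyclohexan-1-one (C6 carbinol epimers)
Conditions: LiN(iPr)2 (1.1 equiv), THF, −78 °C; AcOH
Reagents that add atoms: none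
Why: Kinetic intramolecular aldol addition (6-enolexo) in which the methyl ketone is deprotonated at CH3 (C1) in preference to the hindered methylene groups and adds to the C6 ketone to close ring B; the new carbinol centre is not controlled and is removed in step 8.

Step 8
Reactants: 15 the ring B aldol
Product: 17 (S)-5-(tert-butyldimethylsilyloxy)-3-[(R)-2-methyl-2-(triethylsilyloxy)pent-4-enyl]cyclohex-2-en-1-one, via tertiary mesylate 16 (not isolated)
Conditions: MsCl, Et3N, CH2Cl2, 0 °C → rt
Reagents that add atoms: none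
Why: Sulfene mesylation of the tertiary aldol and E1cB elimination through the C10 ketone enolate can only give the conjugated C1=C6 enone.

Step 9
Reactants: 17 ring B enone
Product: 18 (S)-5-(tert-butyldimethylsilyloxy)-2-iodo-3-[(R)-2-methyl-2-(triethylsilyloxy)pent-4-enyl]cyclohex-2-en-1-one
Conditions: I2, pyridine, CH2Cl2, rt
Reagents that add atoms: iodine, II
Why: α-Iodination of the enone by the pyridine addition–iodination–elimination pathway (Baylis–Hillman type) should put iodine on C1; the β-alkyl group slows the reaction and the isolated terminal alkene does not add iodine irreversibly under these conditions.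

Step 10
Reactants: 18 α-iodo enone
Product: 19 (1S,5S)-5-(tert-butyldimethylsilyloxy)-2-iodo-1-methyl-3-[(R)-2-methyl-2-(triethylsilyloxy)pent-4-enyl]cyclohex-2-en-1-ol
Conditions: MeMgBr, THF, −78 °C
Reagents that add atoms: methylmagnesium bromide, C[Mg]Br
Why: Grignard 1,2-addition to the cyclohexenone carbonyl, expected anti to the C8 silyloxy group (axial attack on the half-chair, as in additions to 5-substituted cyclohexenones), should set C10 with methyl trans and oxygen cis to the C8 oxygen.

Step 11
Reactants: 19 tertiary allylic alcohol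
Product: 20 C10 triethylsilyl ether of 19
Conditions: Et3SiOTf, 2,6-lutidine, CH2Cl2, 0 °C
Reagents that add atoms: triethylsilyl triflate, CC[Si](CC)(CC)OS(=O)(=O)C(F)(F)F
Why: Silyl triflate silylation of the hindered tertiary C10 alcohol should shield it from the oxidants, the acid of step 16 and the acylating agents used later.

Step 12
Reactants: 20 vinyl iodide with terminal alkene
Product: 22 (S)-4-[(3S,5S)-5-(tert-butyldimethylsilyloxy)-2-iodo-3-methyl-3-(triethylsilyloxy)cyclohex-1-enyl]-3-methyl-3-(triethylsilyloxy)butanal, via terminal diol 21 (not isolated)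
Conditions: OsO4 (2 mol %), NaIO4, 2,6-lutidine, dioxane–H2O (3:1), rt
Reagents that add atoms: osmium tetroxide, O=[Os](=O)(=O)=O; sodium periodate, [Na+].[O-]I(=O)(=O)=O
Why: Lemieux–Johnson cleavage in which OsO4 dihydroxylates only the monosubstituted alkene (the tetrasubstituted iodoalkene is too hindered) and NaIO4 cleaves diol 21 to the C2 aldehyde.

Step 13
Reactants: 22 iodo aldehyde
Product: 23 bicyclic allylic alcohol (ring A closed at C1–C2; C2 carbinol epimers; C1=C6 at the ring fusion)
Conditions: CrCl2 (6 equiv), NiCl2 (2 mol %), DMF, rt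
Reagents that add atoms: none
Why: Intramolecular Nozaki–Hiyama–Kishi reaction in which nickel inserts into the vinyl iodide, the vinyl group passes to chromium and adds to the aldehyde to close six-membered ring A; the C2 carbinol forms as a mixture that is oxidised away in step 15, and elimination towards a six-ring allene is not possible.

Step 14
Reactants: 23 bicyclic allylic alcohol
Product: 24 C1–C6 epoxy alcohol (either epoxide face)
Conditions: mCPBA, NaHCO3, CH2Cl2, 0 °C
Reagents that add atoms: 3-chloroperoxybenzoic acid, OOC(=O)c1cccc(Cl)c1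
Why: Prilezhaev epoxidation of the electron-rich tetrasubstituted C1=C6 alkene, helped by the allylic C2 hydroxyl; the face of attack is irrelevant because C1 and C6 lose their stereochemistry in step 16.

Step 15
Reactants: 24 epoxy alcohol
Product: 25 α,β-epoxy ketone (C2 ketone, C1–C6 epoxide)
Conditions: Dess–Martin periodinane, NaHCO3, CH2Cl2, rt
Reagents that add atoms: none
Why: Dess–Martin oxidation of the secondary C2 alcohol should give the epoxy ketone without touching the epoxide or the silyl ethers.

Step 16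
Reactants: 25 α,β-epoxy ketone
Product: 27 (3R,7S,9R)-9-(tert-butyldimethylsilyloxy)-3,7-dimethyl-3,7-bis(triethylsilyloxy)cyclodec-5-yn-1-one, via tosylhydrazone 26 (not isolated)
Conditions: TsNHNH2, AcOH–CH2Cl2 (1:1), −20 °C → rt
Reagents that add atoms: none
Why: Eschenmoser–Tanabe fragmentation in which tosylhydrazone 26 opens the epoxide and loses N2 and p-toluenesulfinate, cleaving the C1–C6 fusion bond to give the C1≡C2 alkyne and the C6 ketone of the ten-membered ring; C1 and C6 cease to be stereocentres and C4, C8, C10 are not touched.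

Step 17
Reactants: 28 methyl 2-(hydroxymethyl)acrylate
Product: 29 methyl 2-[(tert-butyldimethylsilyloxy)methyl]acrylate
Conditions: t-BuMe2SiCl, imidazole, CH2Cl2, 0 °C → rt
Reagents that add atoms: tert-butyldimethylsilyl chloride, CC(C)(C)[Si](C)(C)Cl
Why: Imidazole-promoted silylation of the primary allylic alcohol.

Step 18
Reactants: 29 silyloxymethyl acrylate
Product: 31 methyl 3-(tert-butyldimethylsilyloxy)-2-oxopropanoate, via ozonide 30 (not isolated)
Conditions: O3, CH2Cl2, −78 °C; then Me2S, −78 °C → rt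
Reagents that add atoms: ozone, [O-][O+]=O
Why: Ozonolysis of the 1,1-disubstituted acrylate with reductive work-up should deliver the α-keto ester (C11–C13 unit).

Step 19
Reactants: 27 cyclodecynone; 31 methyl 3-(tert-butyldimethylsilyloxy)-2-oxopropanoate
Product: 32 aldol adduct: 27 carrying at C7 the group C(OH)(CH2OSiMe2t-Bu)CO2Me (C7 and C11 epimers)
Conditions: LiN(iPr)2 (1.1 equiv), THF, −78 °C; then 31, −78 °C; AcOH
Reagents that add atoms: none
Why: Kinetic aldol addition in which LiN(iPr)2 should remove a C7 proton (C5 is neopentyl-like beside the fully substituted C4) and the enolate adds to the ketone carbonyl of the α-keto ester; the new centres C7 and C11 are not controlled and both become sp2 in step 21.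

Step 20
Reactants: 32 aldol adduct (methyl ester)
Product: 33 α-hydroxy-γ-keto carboxylic acid
Conditions: LiOH, THF–H2O (3:1), 0 °C; then dilute HCl to pH 4
Reagents that add atoms: lithium hydroxide, [Li+].[OH-]
Why: Saponification of the activated α-hydroxy ester at 0 °C should be faster than retro-aldol cleavage or loss of the β-silyloxy groups.

Step 21
Reactants: 33 α-hydroxy-γ-keto acid
Product: 36 silyl-protected dienolide (6,12-enol lactone with C5=C6 and C7=C11 on the cyclodecyne), via hydroxy enol lactone 34 (not isolated), via tertiary mesylate 35 (not isolated)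
Conditions: Ac2O, Et3N, DMAP (cat.), CH2Cl2, 0 °C → rt; then MsCl, Et3N, 0 °C → rt
Reagents that add atoms: none
Why: Enol lactonisation of a γ-keto acid (acetic anhydride activates the carboxyl and the C6 enol oxygen closes the five-membered ring, which places C12 on the C6 side of C7–C11) followed by mesylation of the tertiary C11 carbinol and 1,4-elimination with loss of a C5 proton gives the conjugated dienolide; the ten-membered ring with its alkyne only accommodates C4 cis to C7 on the new C5=C6 bond, which is the geometry of the target.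

Step 22
Reactants: 36 silyl-protected dienolide
Product: 37 tetraol (free hydroxyls at C4, C8, C10, C13)
Conditions: HF·pyridine, pyridine, THF, 0 °C → rt
Reagents that add atoms: none
Why: Fluoride cleavage of all four silyl ethers; the dienolide, the alkyne and the tertiary carbinols should tolerate pyridine-buffered HF.

Step 23
Reactants: 37 tetraol
Product: 38 C13 acetate
Conditions: AcCl (1.05 equiv), 2,4,6-collidine, CH2Cl2, −78 °C
Reagents that add atoms: acetyl chloride, CC(Cl)=O
Why: Low-temperature acylation with acetyl chloride and collidine is selective for the only primary alcohol over the secondary and tertiary ones.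

Step 24
Reactants: 38 C13 acetate
Product: 39 C8 methacrylate C13 acetate (cyclodecyne with free C4 and C10 hydroxyls)
Conditions: methacrylic anhydride, Et3N, DMAP (cat.), CH2Cl2, 0 °C
Reagents that add atoms: methacrylic anhydride, C=C(C)C(=O)OC(=O)C(C)=C
Why: DMAP-catalysed acyl transfer esterifies the only secondary alcohol (C8); the two tertiary carbinols are inert under these conditions.

Step 25
Reactants: 39 C8 methacrylate C13 acetate with free C4 and C10 hydroxyls
Product: 40 CNP0394509.1 (target)
Conditions: Ph3PAuNTf2 (5 mol %), CH2Cl2, 4 Å molecular sieves, 0 °C → rt; then Et3N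
Reagents that add atoms: none
Why: The phosphine complex of monovalent gold coordinates the strained ring alkyne C1≡C2, the C4 hydroxyl adds anti at C1, and protodeauration at C2 releases the enol ether and the catalyst. The closest known reaction type is the gold-catalysed cycloisomerisation of homopropargylic alcohols to 2,3-dihydrofurans, run here across the ten-membered ring. The dihydrofuran closes 5-endo-dig; attack at C2 would be 4-exo and give an oxetane, and the C10 hydroxyl could only form a three-membered ring. No stereocentre is made or touched, and anti addition puts C3 cis to oxygen, which is the E-in-ring C1=C2 of the target. The step needs the C4 oxygen to be the only nucleophile within reach and no ionisation at the propargylic C10 carbinol: the C8 and C13 oxygens are acylated, the C6 oxygen is locked in the enol lactone so no carbonyl–alkyne metathesis can occur, and the aprotic medium, low catalyst loading and amine quench disfavour a Meyer–Schuster-type loss of the C10 hydroxyl. The bent cyclodecyne holds the C4 oxygen next to C1, so closure costs little entropy and relieves alkyne strain.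

**Compound list**

1 | (S)-2-methylglycidol | C[C@]1(CO)CO1 | starting material
2 | (R)-2-methylpent-4-ene-1,2-diol | C=CC[C@@](C)(O)CO | intermediate
3 | (R)-2-hydroxy-2-methylpent-4-enyl p-toluenesulfonate (not isolated) | C=CC[C@@](C)(O)COS(=O)(=O)c1ccc(C)cc1 | intermediate
4 | (R)-2-methyl-2-(prop-2-enyl)oxirane | C=CC[C@@]1(C)OC1 | intermediate
5 | 2-methyl-1,3-dithiane | CC1SCCCS1 | starting material
6 | (R)-epichlorohydrin | ClC[C@H]1CO1 | starting material
7 | lithium (R)-1-chloro-3-(2-methyl-1,3-dithian-2-yl)propan-2-olate (not isolated) | CC1(C[C@@H](O[Li])CCl)SCCCS1 | intermediate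
8 | (R)-2-[(2-methyl-1,3-dithian-2-yl)methyl]oxirane | CC1(C[C@@H]2CO2)SCCCS1 | intermediate
9 | 2-(tert-butyldimethylsilyl)-1,3-dithiane | CC(C)(C)[Si](C)(C)C1SCCCS1 | starting material
10 | lithium (R)-1-[2-(tert-butyldimethylsilyl)-1,3-dithian-2-yl]-3-(2-methyl-1,3-dithian-2-yl)propan-2-olate (not isolated) | CC(C)(C)[Si](C)(C)C1(C[C@H](O[Li])CC2(C)SCCCS2)SCCCS1 | intermediate
11 | 2-lithio-1,3-dithiane carrying the 2-(tert-butyldimethylsilyloxy)-3-(2-methyl-1,3-dithian-2-yl)propyl chain, C8 as in 8 (not isolated) | [Li]C1(C[C@H](O[Si](C)(C)C(C)(C)C)CC2(C)SCCCS2)SCCCS1 | intermediate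
12 | 2-[(R)-2-hydroxy-2-methylpent-4-enyl]-2-[(R)-2-(tert-butyldimethylsilyloxy)-3-(2-methyl-1,3-dithian-2-yl)propyl]-1,3-dithiane | C=CC[C@@](C)(O)CC1(C[C@H](O[Si](C)(C)C(C)(C)C)CC2(C)SCCCS2)SCCCS1 | intermediate
13 | C4 triethylsilyl ether of 12 | C=CC[C@@](C)(O[Si](CC)(CC)CC)CC1(C[C@H](O[Si](C)(C)C(C)(C)C)CC2(C)SCCCS2)SCCCS1 | intermediate
14 | (4R,8R)-4-(tert-butyldimethylsilyloxy)-8-methyl-8-(triethylsilyloxy)undec-10-ene-2,6-dione | C=CC[C@@](C)(O[Si](CC)(CC)CC)CC(=O)C[C@H](O[Si](C)(C)C(C)(C)C)CC(C)=O | intermediate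
15 | (5S)-5-(tert-butyldimethylsilyloxy)-3-hydroxy-3-[(R)-2-methyl-2-(triethylsilyloxy)pent-4-enyl]cyclohexan-1-one, carbinol epimers | O=C1CC(O)(C[C@@](C)(CC=C)O[Si](CC)(CC)CC)C[C@H](O[Si](C)(C)C(C)(C)C)C1 | intermediate
16 | methanesulfonate of 15 (not isolated) | O=C1CC(OS(C)(=O)=O)(C[C@@](C)(CC=C)O[Si](CC)(CC)CC)C[C@H](O[Si](C)(C)C(C)(C)C)C1 | intermediate
17 | (S)-5-(tert-butyldimethylsilyloxy)-3-[(R)-2-methyl-2-(triethylsilyloxy)pent-4-enyl]cyclohex-2-en-1-one | O=C1C=C(C[C@@](C)(CC=C)O[Si](CC)(CC)CC)C[C@H](O[Si](C)(C)C(C)(C)C)C1 | intermediate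
18 | (S)-5-(tert-butyldimethylsilyloxy)-2-iodo-3-[(R)-2-methyl-2-(triethylsilyloxy)pent-4-enyl]cyclohex-2-en-1-one | O=C1C(I)=C(C[C@@](C)(CC=C)O[Si](CC)(CC)CC)C[C@H](O[Si](C)(C)C(C)(C)C)C1 | intermediate
19 | (1S,5S)-5-(tert-butyldimethylsilyloxy)-2-iodo-1-methyl-3-[(R)-2-methyl-2-(triethylsilyloxy)pent-4-enyl]cyclohex-2-en-1-ol | C[C@@]1(O)C(I)=C(C[C@@](C)(CC=C)O[Si](CC)(CC)CC)C[C@H](O[Si](C)(C)C(C)(C)C)C1 | intermediate
20 | C10 triethylsilyl ether of 19 | C[C@@]1(O[Si](CC)(CC)CC)C(I)=C(C[C@@](C)(CC=C)O[Si](CC)(CC)CC)C[C@H](O[Si](C)(C)C(C)(C)C)C1 | intermediate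
21 | terminal 1,2-diol from 20, carbinol epimers (not isolated) | C[C@@]1(O[Si](CC)(CC)CC)C(I)=C(C[C@@](C)(CC(O)CO)O[Si](CC)(CC)CC)C[C@H](O[Si](C)(C)C(C)(C)C)C1 | intermediate
22 | (S)-4-[(3S,5S)-5-(tert-butyldimethylsilyloxy)-2-iodo-3-methyl-3-(triethylsilyloxy)cyclohex-1-enyl]-3-methyl-3-(triethylsilyloxy)butanal | C[C@@]1(O[Si](CC)(CC)CC)C(I)=C(C[C@@](C)(CC=O)O[Si](CC)(CC)CC)C[C@H](O[Si](C)(C)C(C)(C)C)C1 | intermediate
23 | bicyclic allylic alcohol: octahydronaphthalene with C1=C6 at the fusion, C2 hydroxyl (epimers), 4-methyl-4-(triethylsilyloxy) in ring A, 10-methyl-10-(triethylsilyloxy) and 8-(tert-butyldimethylsilyloxy) in ring B | OC1C[C@@](C)(O[Si](CC)(CC)CC)CC2=C1[C@@](C)(O[Si](CC)(CC)CC)C[C@@H](O[Si](C)(C)C(C)(C)C)C2 | intermediate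
24 | C1–C6 epoxide of 23 (either face) | OC1C[C@@](C)(O[Si](CC)(CC)CC)CC23OC13[C@@](C)(O[Si](CC)(CC)CC)C[C@@H](O[Si](C)(C)C(C)(C)C)C2 | intermediate
25 | α,β-epoxy ketone (C2 ketone of 24) | O=C1C[C@@](C)(O[Si](CC)(CC)CC)CC23OC13[C@@](C)(O[Si](CC)(CC)CC)C[C@@H](O[Si](C)(C)C(C)(C)C)C2 | intermediate
26 | p-toluenesulfonylhydrazone of 25 (not isolated) | Cc1ccc(cc1)S(=O)(=O)NN=C1C[C@@](C)(O[Si](CC)(CC)CC)CC23OC13[C@@](C)(O[Si](CC)(CC)CC)C[C@@H](O[Si](C)(C)C(C)(C)C)C2 | intermediate
27 | (3R,7S,9R)-9-(tert-butyldimethylsilyloxy)-3,7-dimethyl-3,7-bis(triethylsilyloxy)cyclodec-5-yn-1-one | O=C1C[C@H](O[Si](C)(C)C(C)(C)C)C[C@](C)(O[Si](CC)(CC)CC)C#CC[C@@](C)(O[Si](CC)(CC)CC)C1 | intermediate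
28 | methyl 2-(hydroxymethyl)acrylate | C=C(CO)C(=O)OC | starting material
29 | methyl 2-[(tert-butyldimethylsilyloxy)methyl]acrylate | C=C(CO[Si](C)(C)C(C)(C)C)C(=O)OC | intermediate
30 | ozonide (1,2,4-trioxolane) of 29 (not isolated) | COC(=O)C1(CO[Si](C)(C)C(C)(C)C)OCOO1 | intermediate
31 | methyl 3-(tert-butyldimethylsilyloxy)-2-oxopropanoate | COC(=O)C(=O)CO[Si](C)(C)C(C)(C)C | intermediate
32 | aldol adduct: 27 bearing at C7 the group C(OH)(CH2OSiMe2t-Bu)CO2Me, C7 and C11 epimers | COC(=O)C(O)(CO[Si](C)(C)C(C)(C)C)C1C(=O)C[C@](C)(O[Si](CC)(CC)CC)CC#C[C@@](C)(O[Si](CC)(CC)CC)C[C@H]1O[Si](C)(C)C(C)(C)C | intermediate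
33 | carboxylic acid of 32 | OC(=O)C(O)(CO[Si](C)(C)C(C)(C)C)C1C(=O)C[C@](C)(O[Si](CC)(CC)CC)CC#C[C@@](C)(O[Si](CC)(CC)CC)C[C@H]1O[Si](C)(C)C(C)(C)C | intermediate
34 | hydroxy enol lactone: 6,12-lactone with C6=C7 and sp3 C11 bearing OH and CH2OSiMe2t-Bu (not isolated) | O=C1OC2=C(C1(O)CO[Si](C)(C)C(C)(C)C)[C@H](O[Si](C)(C)C(C)(C)C)C[C@](C)(O[Si](CC)(CC)CC)C#CC[C@@](C)(O[Si](CC)(CC)CC)C2 | intermediate
35 | C11 methanesulfonate of 34 (not isolated) | O=C1OC2=C(C1(OS(C)(=O)=O)CO[Si](C)(C)C(C)(C)C)[C@H](O[Si](C)(C)C(C)(C)C)C[C@](C)(O[Si](CC)(CC)CC)C#CC[C@@](C)(O[Si](CC)(CC)CC)C2 | intermediate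
36 | (4R,8R,10S) dienolide on the cyclodec-1-yne: 6,12-enol lactone with C5=C6 (C4 cis to C7) and C7=C11; 4- and 10-triethylsilyloxy, 8- and 13-tert-butyldimethylsilyloxy | CC(C)(C)[Si](C)(C)O[C@@H]1C[C@](C)(O[Si](CC)(CC)CC)C#CC[C@@](C)(O[Si](CC)(CC)CC)/C=C2/OC(=O)C(CO[Si](C)(C)C(C)(C)C)=C21 | intermediate
37 | (4R,8R,10S) tetraol: 36 with free hydroxyls at C4, C8, C10, C13 | O[C@@H]1C[C@](C)(O)C#CC[C@@](C)(O)/C=C2/OC(=O)C(CO)=C21 | intermediate
38 | C13 acetate of 37 | O[C@@H]1C[C@](C)(O)C#CC[C@@](C)(O)/C=C2/OC(=O)C(COC(C)=O)=C21 | intermediate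
39 | C8 methacrylate C13 acetate, free C4 and C10 hydroxyls, C1≡C2 ring alkyne | C=C(C)C(=O)O[C@@H]1C[C@](C)(O)C#CC[C@@](C)(O)/C=C2/OC(=O)C(COC(C)=O)=C21 | intermediate
40 | CNP0394509.1 | C=C(C)C(=O)O[C@@H]1C[C@](C)(O)C2=CC[C@](C)(/C=C3/OC(=O)C(COC(C)=O)=C31)O2 | target

**Totals**

Total step count: 25.
Longest linear sequence: 22 steps (steps 1, 2, 4–16, 19–25, from 1 to 40).

**Steps most likely to fail**

Step 21. Activation of the tertiary C11 hydroxyl may outrun ring closure. Water is then lost across C7–C11 in the open keto acid and the carboxyl ends up on the C8 side of the new alkene, where it cannot close onto the C6 oxygen. The fallback sets out from 32 and accepts elimination first. MsCl and Et3N convert 32 through the C11 mesylate F1 into the alkylidene keto ester F2 as a mixture of alkene isomers. LiOH in aqueous THF then gives the alkylidene keto acid F3. A catalytic thiolate (PhSH, Et3N) equilibrates the alkene geometry by reversible conjugate addition, and the isomer with the carboxyl beside the ketone is drained as the cyclic hydroxybutenolide F4 (carboxyl adding to the C6 carbonyl). MsCl and Et3N convert F4 through its mesylate F5, by loss of methanesulfonate and a C5 proton, into 36, where the route is rejoined.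

Step 25. Ionisation at the free propargylic C10 carbinol (Meyer–Schuster-type rearrangement), or an acid-promoted 1,2-shift in the α-hydroxy enol ether once formed, may compete with clean 5-endo addition. The fallback sets out from 39 and replaces π-acid catalysis by electrophilic iodoetherification. I2 and NaHCO3 in MeCN at 0 °C should give the iodo enol ether F6 by 5-endo-dig attack of the C4 hydroxyl on the iodonium ion. Radical hydrodeiodination with Bu3SnH and catalytic Et3B in toluene at −78 °C then removes the vinylic iodine and arrives at 40.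

Step 19. Enolisation may not discriminate well enough between C5 and C7, or the C7 enolate may lose the C8 silyloxy group by β-elimination before it adds to 31. The fallback sets out from 27. Silylation under equilibrating conditions (Me3SiOTf, Et3N, CH2Cl2, 0 °C) gives the trimethylsilyl enol ether F7 of the C6–C7 enol, which is purified from any regioisomer. MeLi in THF regenerates the lithium enolate regiospecifically at low temperature, and addition to 31 rejoins the route at 32.

**Further compounds**

F1 | step 21 | C11 methanesulfonate of 32 | COC(=O)C(OS(C)(=O)=O)(CO[Si](C)(C)C(C)(C)C)C1C(=O)C[C@](C)(O[Si](CC)(CC)CC)CC#C[C@@](C)(O[Si](CC)(CC)CC)C[C@H]1O[Si](C)(C)C(C)(C)C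
F2 | step 21 | alkylidene keto ester (C7=C11, both alkene isomers) | COC(=O)C(CO[Si](C)(C)C(C)(C)C)=C1C(=O)C[C@](C)(O[Si](CC)(CC)CC)CC#C[C@@](C)(O[Si](CC)(CC)CC)C[C@H]1O[Si](C)(C)C(C)(C)C
F3 | step 21 | alkylidene keto acid (C7=C11, both alkene isomers) | OC(=O)C(CO[Si](C)(C)C(C)(C)C)=C1C(=O)C[C@](C)(O[Si](CC)(CC)CC)CC#C[C@@](C)(O[Si](CC)(CC)CC)C[C@H]1O[Si](C)(C)C(C)(C)C
F4 | step 21 | hydroxybutenolide (C6 hemiketal lactone, C7=C11) | CC(C)(C)[Si](C)(C)O[C@@H]1C[C@](C)(O[Si](CC)(CC)CC)C#CC[C@@](C)(O[Si](CC)(CC)CC)CC2(O)OC(=O)C(CO[Si](C)(C)C(C)(C)C)=C21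
F5 | step 21 | C6 methanesulfonate of the hydroxybutenolide | CC(C)(C)[Si](C)(C)O[C@@H]1C[C@](C)(O[Si](CC)(CC)CC)C#CC[C@@](C)(O[Si](CC)(CC)CC)CC2(OS(C)(=O)=O)OC(=O)C(CO[Si](C)(C)C(C)(C)C)=C21
F6 | step 25 | C2 iodo enol ether of the target skeleton | C=C(C)C(=O)O[C@@H]1C[C@](C)(O)C2=C(I)C[C@](C)(/C=C3/OC(=O)C(COC(C)=O)=C31)O2
F7 | step 19 | C6–C7 trimethylsilyl enol ether of 27 | C[Si](C)(C)OC1=C[C@H](O[Si](C)(C)C(C)(C)C)C[C@](C)(O[Si](CC)(CC)CC)C#CC[C@@](C)(O[Si](CC)(CC)CC)C1
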